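No order in free catalyst can be read from the north-west run, since no earlier run changes its charge, so the next flask must change that charge: we take half the free catalyst and leave the substrates and reagent as they were.

all flasks: left-handed substrate 0.050 M; right-handed substrate 0.050 M

| charge | reagent | free catalyst | remark |
|---|---|---|---|
| north-west | 0.055 M | 3.2 mM | run made earlier |
| flask | 0.0550 M | 1.6 mM |  |

north-west run (percent of the left-handed substrate and right-handed substrate together charged)

| time / min | left-handed product / % | left-handed substrate / % |
|---|---|---|
| 2.00 | 13 | 34 |
| 4.00 | 20 | 27 |
| 6.00 | 24 | 24 |
| 12.0 | 34 | 18 |
| 25.0 | 35 | 14 |

(each reading ± 2 percentage points)

- apparent order in free catalyst when 50% of the left-handed substrate and right-handed substrate together are converted (percent change of the rate of making left-handed product for one percent more free catalyst charged)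

We reckon in turnovers (the turnover number), meaning moles of reagent used per mole of free catalyst charged. To reach the asked conversion the flask needs 31.2 turnovers and the north-west run 15.6, of which its last reading shows about 10.9 as left-handed product. The reagent charged to the flask allows 34.4 turnovers, so by this count 3.12 are left at the moment asked, and these spare turnovers, the reagent unused at the asked conversion per free catalyst charged, are the quantity we watch in the new flask. As a concentration the spare reagent is 0.00500 M in both flasks, which is 9.09% of the charge. If the reagent goes through the catalytic steps and free catalyst has fallen to the same share of its charge in both flasks, the two rates at that conversion differ as the charges do, and our own reckoning gives an order of 1. We watch that reserve for a slip from this order.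

The forecast also gives 1, on its own grounds: “If every route is catalytic, composition at fixed conversion is independent of catalyst charge”.

The flask gives 1.1, with the asked conversion reached at 21.0 h, and its steps are these:

    reagent + free catalyst + left-handed substrate → free catalyst + left-handed product (k = 1400 /M²/min)
    reagent + free catalyst + right-handed substrate → free catalyst + right-handed product (k = 75.0 /M²/min)
    2 free catalyst → spent catalyst (k = 20.0 /M/min)
    reagent → decomposition product (k = 3.90 × 10⁻⁵ /min)

One step uses reagent without free catalyst, and the flask holds 5.31 × 10⁻⁴ M of decomposition product after 40.0 h. That is the equivalent of 0.332 turnovers out of the 3.12 spare ones, the products made past the asked conversion have taken a further 0.448, and the reagent then left in the flask, 6.82% of its charge, amounts to 2.34 turnovers.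

(Readings and results stem from a simulated flask for an exercise.)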